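**Retrosynthetic overview**
1. The only ring is the 28-membered macrocycle. It is closed in the penultimate step by forming the C2′–O ester bond (tethered carboxylate onto a racemic α-bromo amide, stereoconvergent copper catalysis); global desilylation ends the route.
2. The seco acid comes from late azide displacement and Staudinger reduction at C24, then N-acylation with racemic 2-bromopentanoyl chloride.
3. Chain union: C17–C18 by B-alkyl Suzuki coupling (eastern alkene C18–C24 plus a bromodiene); C15–C16 by hydrozirconation/Negishi coupling of the western alkyne (C1–C15) with (E)-2-bromo-1-iodo-3-methoxypropene.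
4. Western half: meso-anhydride desymmetrisation (C2, C4), hydrolytic kinetic resolution of a terminal epoxide (C9) and Rh-catalysed conjugate alkynylation (C13), joined by Cu-catalysed alkyl–alkyl coupling and Grignard epoxide opening.
5. Eastern half: ethyl (S)-4-chloro-3-hydroxybutanoate (C23) plus reagent-controlled anti γ-silylallylboration/Tamao oxidation (C20, C21).

Assumption: chain atoms are numbered C1 (lactone carbonyl) to C24 (CH2N) and C1′–C5′ for the 2-hydroxypentanoyl unit; the ligand enantiomer in step 21 is chosen so that the 2′S macrocycle is formed; for every other catalyst-controlled step the catalyst antipode named is the one expected by analogy to give the drawn configuration, and its mirror image is used if the sense proves opposite.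

**Route**

Step 1
Reactants: 1 meso-2,4-dimethylglutaric anhydride [(3R,5S)-3,5-dimethyloxane-2,6-dione]
Product: 2 (2R,4S)-5-methoxy-2,4-dimethyl-5-oxopentanoic acid
Conditions: MeOH (10 equiv), (DHQD)2AQN (10 mol %), Et2O, −30 °C
Reagents that add atoms: methanol, CO
Why: Cinchona-alkaloid-catalysed desymmetrising alcoholysis of a meso anhydride; general-base delivery of methanol to one enantiotopic carbonyl fixes both methyl-bearing centres (future C2 S and C4 S, syn) at once.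

Step 2
Reactants: 2 (2R,4S)-5-methoxy-2,4-dimethyl-5-oxopentanoic acid
Product: 3 methyl (2S,4R)-5-hydroxy-2,4-dimethylpentanoate
Conditions: BH3·SMe2, THF, 0 °C to rt; MeOH quench; used crude
Reagents that add atoms: none
Why: Chemoselective borane reduction of a carboxylic acid beside a methyl ester; no stereocentre is touched.

Step 3
Reactants: 3 methyl (2S,4R)-5-hydroxy-2,4-dimethylpentanoate
Product: 4 methyl (2S,4R)-5-iodo-2,4-dimethylpentanoate
Conditions: I2, PPh3, imidazole, CH2Cl2, 0 °C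
Reagents that add atoms: iodine, II
Why: Appel-type iodination of a primary alcohol under neutral conditions, which also removes the risk of δ-lactonisation.

Step 4
Reactants: 4 methyl (2S,4R)-5-iodo-2,4-dimethylpentanoate; 5 pent-4-en-1-ylmagnesium bromide
Product: 6 methyl (2S,4S)-2,4-dimethyldec-9-enoate
Conditions: Li2CuCl4 (3 mol %), THF/NMP, −20 to 0 °C
Reagents that add atoms: none
Why: Copper-catalysed alkyl–alkyl Grignard cross-coupling (Kochi/Cahiez type) is much faster than Grignard addition to the hindered α-branched methyl ester; the descriptor at C4 changes to S only through CIP priorities.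

Step 5
Reactants: 6 methyl (2S,4S)-2,4-dimethyldec-9-enoate
Product: 7 methyl (2S,4S)-2,4-dimethyl-8-(oxiran-2-yl)octanoate (1:1 epimers at C9)
Conditions: mCPBA, NaHCO3, CH2Cl2, 0 °C to rt
Reagents that add atoms: mCPBA, OOC(=O)c1cccc(Cl)c1
Why: Prilezhaev epoxidation of the terminal alkene; the remote centres give no facial bias, so the C9 epimers are resolved in the next step.

Step 6
Reactants: 7 methyl (2S,4S)-2,4-dimethyl-8-(oxiran-2-yl)octanoate
Product: 8 methyl (2S,4S)-2,4-dimethyl-8-[(2R)-oxiran-2-yl]octanoate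
Conditions: (R,R)-(salen)Co(OAc) [salen = N,N′-bis(3,5-di-tert-butylsalicylidene)-1,2-cyclohexanediamine dianion] (0.5 mol %), H2O (0.55 equiv), THF, 0 °C to rt
Reagents that add atoms: none
Why: Jacobsen hydrolytic kinetic resolution; cooperative bimetallic epoxide activation hydrolyses the (9S)-epimer selectively and leaves the (9R)-epoxide (C9 set by catalyst control, maximum 50 % yield).

Step 7
Reactants: 9 (E)-pent-2-enal; 10 ethynyltri(propan-2-yl)silane
Product: 12 (3R)-3-ethyl-5-[tri(propan-2-yl)silyl]pent-4-yn-1-ol, via alkynyl aldehyde 11 (not isolated)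
Conditions: [Rh(OAc)(C2H4)2]2 (2.5 mol %), (S)-DTBM-SEGPHOS (5.5 mol %), MeOH, 40 °C; then NaBH4, 0 °C
Reagents that add atoms: none
Why: Rhodium-catalysed asymmetric conjugate alkynylation of an enal, in which the bisphosphine selects the enal face and sets C13 (R), followed by borohydride reduction of the β-alkynyl aldehyde in the same pot.

Step 8
Reactants: 12 (3R)-3-ethyl-5-[tri(propan-2-yl)silyl]pent-4-yn-1-ol
Product: 13 [(3R)-5-bromo-3-ethylpent-1-yn-1-yl]tri(propan-2-yl)silane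
Conditions: CBr4, PPh3, CH2Cl2, 0 °C
Reagents that add atoms: carbon tetrabromide, BrC(Br)(Br)Br
Why: Appel bromination of a primary alcohol; the stereocentre is not involved.

Step 9
Reactants: 13 [(3R)-5-bromo-3-ethylpent-1-yn-1-yl]tri(propan-2-yl)silane; 8 methyl (2S,4S)-2,4-dimethyl-8-[(2R)-oxiran-2-yl]octanoate
Product: 16 methyl (2S,4S,9R,13R)-9-[(tert-butyldimethylsilyl)oxy]-13-ethyl-2,4-dimethyl-15-[tri(propan-2-yl)silyl]pentadec-14-ynoate, via Grignard reagent 14 (not isolated), via bromomagnesium alkoxide 15 (not isolated)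
Conditions: 13 (1.4 equiv), Mg, THF, 40 °C; then 8, CuI (10 mol %), THF, −40 to −20 °C; then 2,6-lutidine, TBSOTf, −78 to 0 °C
Reagents that add atoms: tert-butyldimethylsilyl triflate, CC(C)(C)[Si](C)(C)OS(=O)(=O)C(F)(F)F
Why: Copper-catalysed Grignard opening of the terminal epoxide at CH2 (C10–C11 bond, C9 configuration retained) outruns attack on the hindered ester at low temperature, and the magnesium alkoxide is trapped in situ as the TBS ether.

Step 10
Reactants: 16 methyl (2S,4S,9R,13R)-9-[(tert-butyldimethylsilyl)oxy]-13-ethyl-2,4-dimethyl-15-[tri(propan-2-yl)silyl]pentadec-14-ynoate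
Product: 18 methyl (2S,4S,9R,13R)-9-[(tert-butyldimethylsilyl)oxy]-13-ethyl-2,4-dimethylpentadec-14-ynoate, via silver acetylide 17 (not isolated)
Conditions: AgF (1.5 equiv), MeOH/THF, rt, dark; then 1 M HCl, 0 °C
Reagents that add atoms: none
Why: Silver-fluoride C(sp)–Si cleavage proceeds through the silver acetylide and leaves the secondary TBS ether and the ester untouched.

Step 11
Reactants: 19 3-methoxyprop-1-yne
Product: 20 (1E)-2-bromo-1-iodo-3-methoxyprop-1-ene
Conditions: IBr (1.0 equiv), CH2Cl2, −78 to 0 °C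
Reagents that add atoms: iodine monobromide, IBr
Why: Anti iodobromination of a terminal alkyne through the iodonium ion puts iodine on the terminal carbon, cis to CH2OMe and trans to bromine, which fixes the later C16=C17 geometry.

Step 12
Reactants: 18 methyl (2S,4S,9R,13R)-9-[(tert-butyldimethylsilyl)oxy]-13-ethyl-2,4-dimethylpentadec-14-ynoate; 20 (1E)-2-bromo-1-iodo-3-methoxyprop-1-ene
Product: 23 methyl (2S,4S,9R,13R,14E,16E)-17-bromo-9-[(tert-butyldimethylsilyl)oxy]-13-ethyl-18-methoxy-2,4-dimethyloctadeca-14,16-dienoate, via alkenylzirconocene chloride 21 (not isolated), via alkenylzinc chloride 22 (not isolated)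
Conditions: Cp2Zr(H)Cl (1.3 equiv), THF, rt; ZnCl2 (1.5 equiv), 0 °C; 20 (1.2 equiv), Pd(PPh3)4 (5 mol %), rt
Reagents that add atoms: none
Why: Syn hydrozirconation gives the (E)-alkenyl metal, and Negishi coupling after Zr-to-Zn transmetalation takes place only at the C–I bond with retention, giving the 14E diene with C15 cis to CH2OMe.

Step 13
Reactants: 24 ethyl (3S)-4-chloro-3-hydroxybutanoate
Product: 25 ethyl (3S)-3-[(tert-butyldimethylsilyl)oxy]-4-chlorobutanoate
Conditions: TBSCl, imidazole, DMF, rt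
Reagents that add atoms: tert-butyldimethylsilyl chloride, CC(C)(C)[Si](C)(C)Cl
Why: Standard silylation of the secondary alcohol; the chiral-pool centre becomes C23 (S).

Step 14
Reactants: 25 ethyl (3S)-3-[(tert-butyldimethylsilyl)oxy]-4-chlorobutanoate
Product: 26 (3S)-3-[(tert-butyldimethylsilyl)oxy]-4-chlorobutanal
Conditions: i-Bu2AlH (1.05 equiv), CH2Cl2, −78 °C; Rochelle salt work-up
Reagents that add atoms: none
Why: Low-temperature half-reduction of the ester through the stable tetrahedral aluminate gives the aldehyde without touching the chloride or silyl ether.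

Step 15
Reactants: 26 (3S)-3-[(tert-butyldimethylsilyl)oxy]-4-chlorobutanal; 27 N-[dimethyl(prop-2-en-1-yl)silyl]-N-(propan-2-yl)propan-2-amine [allyl(diisopropylamino)dimethylsilane]
Product: 31 (3R,4S,6S)-6-[(tert-butyldimethylsilyl)oxy]-7-chlorohept-1-ene-3,4-diol, via lithiated allylsilane 28 (not isolated), via silylallyl diisopinocampheylborane 29 (not isolated), via borinate adduct 30 (not isolated)
Conditions: 27, n-BuLi, TMEDA, Et2O, 0 °C; (+)-Ipc2BOMe, −78 °C; BF3·OEt2; 26, −78 °C; then KF, KHCO3, 30 % H2O2, THF/MeOH, rt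
Reagents that add atoms: hydrogen peroxide, OO
Why: Brown-type asymmetric allylboration with an (E)-γ-silylallyl diisopinocampheylborane; the Ipc groups select the aldehyde face (C21 S), the chair transition state gives the anti relationship, and Tamao–Fleming oxidation replaces Si by OH with retention (C20 R).

Step 16
Reactants: 31 (3R,4S,6S)-6-[(tert-butyldimethylsilyl)oxy]-7-chlorohept-1-ene-3,4-diol
Product: 32 (3R,4S,6S)-3,4,6-tris[(tert-butyldimethylsilyl)oxy]-7-chlorohept-1-ene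
Conditions: TBSOTf (2.5 equiv), 2,6-lutidine, CH2Cl2, 0 °C
Reagents that add atoms: tert-butyldimethylsilyl triflate, CC(C)(C)[Si](C)(C)OS(=O)(=O)C(F)(F)F
Why: Silyl triflate bis-silylation of the hindered vicinal diol gives a uniformly fluoride-labile protecting-group set.

Step 17
Reactants: 32 (3R,4S,6S)-3,4,6-tris[(tert-butyldimethylsilyl)oxy]-7-chlorohept-1-ene; 23 methyl (2S,4S,9R,13R,14E,16E)-17-bromo-9-[(tert-butyldimethylsilyl)oxy]-13-ethyl-18-methoxy-2,4-dimethyloctadeca-14,16-dienoate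
Product: 34 methyl (2S,4S,9R,13R,14E,16Z,20R,21S,23S)-9,20,21,23-tetrakis[(tert-butyldimethylsilyl)oxy]-24-chloro-13-ethyl-17-(methoxymethyl)-2,4-dimethyltetracosa-14,16-dienoate, via B-alkyl-9-BBN 33 (not isolated)
Conditions: 32 (1.4 equiv), 9-BBN, THF, rt; then 3 M aq. Cs2CO3, 23, Pd(dppf)Cl2 (10 mol %), AsPh3 (10 mol %), DMF, rt to 40 °C
Reagents that add atoms: none
Why: Anti-Markovnikov hydroboration of the terminal alkene and B-alkyl Suzuki–Miyaura coupling at the alkenyl C–Br bond with retention form C17–C18 and the 16Z trisubstituted alkene; the alkyl chloride and ester are inert.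

Step 18
Reactants: 34 methyl (2S,4S,9R,13R,14E,16Z,20R,21S,23S)-9,20,21,23-tetrakis[(tert-butyldimethylsilyl)oxy]-24-chloro-13-ethyl-17-(methoxymethyl)-2,4-dimethyltetracosa-14,16-dienoate
Product: 35 methyl (2S,4S,9R,13R,14E,16Z,20R,21S,23S)-24-azido-9,20,21,23-tetrakis[(tert-butyldimethylsilyl)oxy]-13-ethyl-17-(methoxymethyl)-2,4-dimethyltetracosa-14,16-dienoate
Conditions: NaN3 (3 equiv), NaI (0.2 equiv), DMF, 75 °C
Reagents that add atoms: sodium azide, [Na+].[N-]=[N+]=[N-]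
Why: Iodide-assisted SN2 azidation of the primary chloride forms the C24–N bond without touching C23.

Step 19
Reactants: 35 methyl (2S,4S,9R,13R,14E,16Z,20R,21S,23S)-24-azido-9,20,21,23-tetrakis[(tert-butyldimethylsilyl)oxy]-13-ethyl-17-(methoxymethyl)-2,4-dimethyltetracosa-14,16-dienoate
Product: 36 (2S,4S,9R,13R,14E,16Z,20R,21S,23S)-24-azido-9,20,21,23-tetrakis[(tert-butyldimethylsilyl)oxy]-13-ethyl-17-(methoxymethyl)-2,4-dimethyltetracosa-14,16-dienoic acid
Conditions: LiOH·H2O (5 equiv), THF/MeOH/H2O, 40 °C; then 1 M HCl to pH 4, 0 °C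
Reagents that add atoms: lithium hydroxide, [Li+].[OH-]
Why: Saponification of the methyl ester; the carboxylate formed protects C2 against enolisation, and azide, TBS ethers and diene are base-stable.

Step 20
Reactants: 36 (2S,4S,9R,13R,14E,16Z,20R,21S,23S)-24-azido-9,20,21,23-tetrakis[(tert-butyldimethylsilyl)oxy]-13-ethyl-17-(methoxymethyl)-2,4-dimethyltetracosa-14,16-dienoic acid; 37 (2RS)-2-bromopentanoyl chloride
Product: 40 (2S,4S,9R,13R,14E,16Z,20R,21S,23S)-24-[(2RS)-2-bromopentanamido]-9,20,21,23-tetrakis[(tert-butyldimethylsilyl)oxy]-13-ethyl-17-(methoxymethyl)-2,4-dimethyltetracosa-14,16-dienoic acid, via iminophosphorane 38 (not isolated), via amino acid 39 (not isolated)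
Conditions: PMe3 (1.5 equiv), THF/H2O, rt; evaporate volatiles; then NaHCO3, 37 (1.1 equiv), THF/H2O, 0 °C
Reagents that add atoms: none
Why: Staudinger reduction of the azide followed by Schotten–Baumann N-acylation, in which the amine is acylated far faster than the carboxylate and all hydroxyls are silylated.

Step 21
Reactants: 40 (2S,4S,9R,13R,14E,16Z,20R,21S,23S)-24-[(2RS)-2-bromopentanamido]-9,20,21,23-tetrakis[(tert-butyldimethylsilyl)oxy]-13-ethyl-17-(methoxymethyl)-2,4-dimethyltetracosa-14,16-dienoic acid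
Product: 41 9,20,21,23-tetrakis-O-(tert-butyldimethylsilyl) ether of the target macrocycle (2′S; ester O2′–C1, amide N24–C1′)
Conditions: Cu(MeCN)4PF6 (15 mol %), tBu-BOX [2,2′-(propane-2,2-diyl)bis(4-tert-butyl-4,5-dihydro-1,3-oxazole)] (18 mol %) of the handedness that delivers (2′S)-41, K3PO4 (2 equiv), 2-MeTHF/toluene, syringe-pump addition to 1 mM, 25 °C, argon
Reagents that add atoms: none
Why: Proposed new method: a monovalent copper–bis(oxazoline) complex binds the tethered carboxylate and abstracts bromine from the α-bromo amide to give a planar α-amido radical (erasing the C2′ configuration of both epimers) and a divalent copper carboxylate, radical capture gives a trivalent alkylcopper carboxylate, and ligand-controlled C–O reductive elimination closes the 28-membered ring and sets C2′ (S) from the racemic bromide, while the low stationary concentration and the slow uncatalysed SN2 in a non-polar medium suppress oligomers and unselective background; the closest known reaction types are intermolecular copper-catalysed enantioconvergent substitution of racemic α-halo amides by oxygen nucleophiles and enantioselective copper-carboxylate radical C–O bond formation in alkene oxy-functionalisation.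

Step 22
Reactants: 41 9,20,21,23-tetrakis-O-(tert-butyldimethylsilyl) ether of the target macrocycle
Product: 42 CNP0221503.3, the 28-membered macrocycle formed from (2S)-2-hydroxypentanoic acid and (2S,4S,9R,13R,14E,16Z,20R,21S,23S)-24-amino-13-ethyl-9,20,21,23-tetrahydroxy-17-(methoxymethyl)-2,4-dimethyltetracosa-14,16-dienoic acid (ester through O2′–C1, amide through N24–C1′)
Conditions: HF·pyridine, pyridine, THF, 0 °C to rt
Reagents that add atoms: none
Why: Buffered fluoride-mediated global desilylation removes the four TBS ethers without harming the diene, the allylic methyl ether, the lactone or any stereocentre.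

**Compound list**
1 | meso-2,4-dimethylglutaric anhydride, (3R,5S)-3,5-dimethyloxane-2,6-dione | O=C1OC(=O)[C@@H](C)C[C@H]1C | starting material
2 | (2R,4S)-5-methoxy-2,4-dimethyl-5-oxopentanoic acid | COC(=O)[C@@H](C)C[C@@H](C)C(=O)O | intermediate
3 | methyl (2S,4R)-5-hydroxy-2,4-dimethylpentanoate | COC(=O)[C@@H](C)C[C@@H](C)CO | intermediate
4 | methyl (2S,4R)-5-iodo-2,4-dimethylpentanoate | COC(=O)[C@@H](C)C[C@@H](C)CI | intermediate
5 | pent-4-en-1-ylmagnesium bromide | C=CCCC[Mg]Br | starting material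
6 | methyl (2S,4S)-2,4-dimethyldec-9-enoate | COC(=O)[C@@H](C)C[C@@H](C)CCCCC=C | intermediate
7 | methyl (2S,4S)-2,4-dimethyl-8-(oxiran-2-yl)octanoate, 1:1 C9 epimers | COC(=O)[C@@H](C)C[C@@H](C)CCCCC1CO1 | intermediate
8 | methyl (2S,4S)-2,4-dimethyl-8-[(2R)-oxiran-2-yl]octanoate | COC(=O)[C@@H](C)C[C@@H](C)CCCC[C@@H]1CO1 | intermediate
9 | (E)-pent-2-enal | CC/C=C/C=O | starting material
10 | ethynyltri(propan-2-yl)silane | C#C[Si](C(C)C)(C(C)C)C(C)C | starting material
11 | (3R)-3-ethyl-5-[tri(propan-2-yl)silyl]pent-4-ynal | O=CC[C@@H](CC)C#C[Si](C(C)C)(C(C)C)C(C)C | intermediate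
12 | (3R)-3-ethyl-5-[tri(propan-2-yl)silyl]pent-4-yn-1-ol | OCC[C@@H](CC)C#C[Si](C(C)C)(C(C)C)C(C)C | intermediate
13 | [(3R)-5-bromo-3-ethylpent-1-yn-1-yl]tri(propan-2-yl)silane | BrCC[C@@H](CC)C#C[Si](C(C)C)(C(C)C)C(C)C | intermediate
14 | {(3R)-3-ethyl-5-[tri(propan-2-yl)silyl]pent-4-yn-1-yl}magnesium bromide | Br[Mg]CC[C@@H](CC)C#C[Si](C(C)C)(C(C)C)C(C)C | intermediate
15 | bromomagnesium alkoxide of methyl (2S,4S,9R,13R)-13-ethyl-9-hydroxy-2,4-dimethyl-15-[tri(propan-2-yl)silyl]pentadec-14-ynoate | COC(=O)[C@@H](C)C[C@@H](C)CCCC[C@@H](O[Mg]Br)CCC[C@@H](CC)C#C[Si](C(C)C)(C(C)C)C(C)C | intermediate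
16 | methyl (2S,4S,9R,13R)-9-[(tert-butyldimethylsilyl)oxy]-13-ethyl-2,4-dimethyl-15-[tri(propan-2-yl)silyl]pentadec-14-ynoate | COC(=O)[C@@H](C)C[C@@H](C)CCCC[C@@H](O[Si](C)(C)C(C)(C)C)CCC[C@@H](CC)C#C[Si](C(C)C)(C(C)C)C(C)C | intermediate
17 | silver acetylide of 18 | COC(=O)[C@@H](C)C[C@@H](C)CCCC[C@@H](O[Si](C)(C)C(C)(C)C)CCC[C@@H](CC)C#C[Ag] | intermediate
18 | methyl (2S,4S,9R,13R)-9-[(tert-butyldimethylsilyl)oxy]-13-ethyl-2,4-dimethylpentadec-14-ynoate | COC(=O)[C@@H](C)C[C@@H](C)CCCC[C@@H](O[Si](C)(C)C(C)(C)C)CCC[C@@H](CC)C#C | intermediate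
19 | 3-methoxyprop-1-yne | COCC#C | starting material
20 | (1E)-2-bromo-1-iodo-3-methoxyprop-1-ene | I/C=C(\COC)Br | intermediate
21 | (E)-alkenylzirconocene chloride from 18 (Zr on C15) | COC(=O)[C@@H](C)C[C@@H](C)CCCC[C@@H](O[Si](C)(C)C(C)(C)C)CCC[C@@H](CC)/C=C/[Zr](Cl)(C1C=CC=C1)C1C=CC=C1 | intermediate
22 | (E)-alkenylzinc chloride from 18 (Zn on C15) | COC(=O)[C@@H](C)C[C@@H](C)CCCC[C@@H](O[Si](C)(C)C(C)(C)C)CCC[C@@H](CC)/C=C/[Zn]Cl | intermediate
23 | methyl (2S,4S,9R,13R,14E,16E)-17-bromo-9-[(tert-butyldimethylsilyl)oxy]-13-ethyl-18-methoxy-2,4-dimethyloctadeca-14,16-dienoate | COC(=O)[C@@H](C)C[C@@H](C)CCCC[C@@H](O[Si](C)(C)C(C)(C)C)CCC[C@@H](CC)/C=C/C=C(\COC)Br | intermediate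
24 | ethyl (3S)-4-chloro-3-hydroxybutanoate | CCOC(=O)C[C@H](O)CCl | starting material
25 | ethyl (3S)-3-[(tert-butyldimethylsilyl)oxy]-4-chlorobutanoate | CCOC(=O)C[C@H](O[Si](C)(C)C(C)(C)C)CCl | intermediate
26 | (3S)-3-[(tert-butyldimethylsilyl)oxy]-4-chlorobutanal | O=CC[C@H](O[Si](C)(C)C(C)(C)C)CCl | intermediate
27 | allyl(diisopropylamino)dimethylsilane | C=CC[Si](C)(C)N(C(C)C)C(C)C | starting material
28 | (E)-3-lithio-1-[(diisopropylamino)dimethylsilyl]prop-1-ene | [Li]C/C=C/[Si](C)(C)N(C(C)C)C(C)C | intermediate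
29 | (E)-3-[(diisopropylamino)dimethylsilyl]allyl-bis[(+)-isopinocampheyl]borane | C(/C=C/[Si](C)(C)N(C(C)C)C(C)C)B([C@H]1C[C@H]2C[C@@H]([C@@H]1C)C2(C)C)[C@H]1C[C@H]2C[C@@H]([C@@H]1C)C2(C)C | intermediate
30 | bis[(+)-isopinocampheyl]borinate of (3R,4S,6S)-6-[(tert-butyldimethylsilyl)oxy]-7-chloro-3-[(diisopropylamino)dimethylsilyl]hept-1-en-4-ol | C=C[C@@H]([Si](C)(C)N(C(C)C)C(C)C)[C@@H](OB([C@H]1C[C@H]2C[C@@H]([C@@H]1C)C2(C)C)[C@H]1C[C@H]2C[C@@H]([C@@H]1C)C2(C)C)C[C@H](O[Si](C)(C)C(C)(C)C)CCl | intermediate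
31 | (3R,4S,6S)-6-[(tert-butyldimethylsilyl)oxy]-7-chlorohept-1-ene-3,4-diol | C=C[C@@H](O)[C@@H](O)C[C@H](O[Si](C)(C)C(C)(C)C)CCl | intermediate
32 | (3R,4S,6S)-3,4,6-tris[(tert-butyldimethylsilyl)oxy]-7-chlorohept-1-ene | C=C[C@@H](O[Si](C)(C)C(C)(C)C)[C@@H](O[Si](C)(C)C(C)(C)C)C[C@H](O[Si](C)(C)C(C)(C)C)CCl | intermediate
33 | 9-[(3R,4S,6S)-3,4,6-tris[(tert-butyldimethylsilyl)oxy]-7-chloroheptyl]-9-borabicyclo[3.3.1]nonane | B1(C2CCCC1CCC2)CC[C@@H](O[Si](C)(C)C(C)(C)C)[C@@H](O[Si](C)(C)C(C)(C)C)C[C@H](O[Si](C)(C)C(C)(C)C)CCl | intermediate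
34 | methyl (2S,4S,9R,13R,14E,16Z,20R,21S,23S)-9,20,21,23-tetrakis[(tert-butyldimethylsilyl)oxy]-24-chloro-13-ethyl-17-(methoxymethyl)-2,4-dimethyltetracosa-14,16-dienoate | COC(=O)[C@@H](C)C[C@@H](C)CCCC[C@@H](O[Si](C)(C)C(C)(C)C)CCC[C@@H](CC)/C=C/C=C(\COC)CC[C@@H](O[Si](C)(C)C(C)(C)C)[C@@H](O[Si](C)(C)C(C)(C)C)C[C@H](O[Si](C)(C)C(C)(C)C)CCl | intermediate
35 | methyl (2S,4S,9R,13R,14E,16Z,20R,21S,23S)-24-azido-9,20,21,23-tetrakis[(tert-butyldimethylsilyl)oxy]-13-ethyl-17-(methoxymethyl)-2,4-dimethyltetracosa-14,16-dienoate | COC(=O)[C@@H](C)C[C@@H](C)CCCC[C@@H](O[Si](C)(C)C(C)(C)C)CCC[C@@H](CC)/C=C/C=C(\COC)CC[C@@H](O[Si](C)(C)C(C)(C)C)[C@@H](O[Si](C)(C)C(C)(C)C)C[C@H](O[Si](C)(C)C(C)(C)C)CN=[N+]=[N-] | intermediate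
36 | (2S,4S,9R,13R,14E,16Z,20R,21S,23S)-24-azido-9,20,21,23-tetrakis[(tert-butyldimethylsilyl)oxy]-13-ethyl-17-(methoxymethyl)-2,4-dimethyltetracosa-14,16-dienoic acid | OC(=O)[C@@H](C)C[C@@H](C)CCCC[C@@H](O[Si](C)(C)C(C)(C)C)CCC[C@@H](CC)/C=C/C=C(\COC)CC[C@@H](O[Si](C)(C)C(C)(C)C)[C@@H](O[Si](C)(C)C(C)(C)C)C[C@H](O[Si](C)(C)C(C)(C)C)CN=[N+]=[N-] | intermediate
37 | (2RS)-2-bromopentanoyl chloride | CCCC(Br)C(=O)Cl | starting material
38 | P,P,P-trimethyl iminophosphorane of the C24 amine (from 36) | OC(=O)[C@@H](C)C[C@@H](C)CCCC[C@@H](O[Si](C)(C)C(C)(C)C)CCC[C@@H](CC)/C=C/C=C(\COC)CC[C@@H](O[Si](C)(C)C(C)(C)C)[C@@H](O[Si](C)(C)C(C)(C)C)C[C@H](O[Si](C)(C)C(C)(C)C)CN=P(C)(C)C | intermediate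
39 | (2S,4S,9R,13R,14E,16Z,20R,21S,23S)-24-amino-9,20,21,23-tetrakis[(tert-butyldimethylsilyl)oxy]-13-ethyl-17-(methoxymethyl)-2,4-dimethyltetracosa-14,16-dienoic acid | OC(=O)[C@@H](C)C[C@@H](C)CCCC[C@@H](O[Si](C)(C)C(C)(C)C)CCC[C@@H](CC)/C=C/C=C(\COC)CC[C@@H](O[Si](C)(C)C(C)(C)C)[C@@H](O[Si](C)(C)C(C)(C)C)C[C@H](O[Si](C)(C)C(C)(C)C)CN | intermediate
40 | (2S,4S,9R,13R,14E,16Z,20R,21S,23S)-24-[(2RS)-2-bromopentanamido]-9,20,21,23-tetrakis[(tert-butyldimethylsilyl)oxy]-13-ethyl-17-(methoxymethyl)-2,4-dimethyltetracosa-14,16-dienoic acid | OC(=O)[C@@H](C)C[C@@H](C)CCCC[C@@H](O[Si](C)(C)C(C)(C)C)CCC[C@@H](CC)/C=C/C=C(\COC)CC[C@@H](O[Si](C)(C)C(C)(C)C)[C@@H](O[Si](C)(C)C(C)(C)C)C[C@H](O[Si](C)(C)C(C)(C)C)CNC(=O)C(Br)CCC | intermediate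
41 | 9,20,21,23-tetrakis-O-(tert-butyldimethylsilyl) ether of the target macrocycle (2′S) | CCC[C@@H]1OC(=O)[C@@H](C)C[C@@H](C)CCCC[C@@H](O[Si](C)(C)C(C)(C)C)CCC[C@@H](CC)/C=C/C=C(\COC)CC[C@@H](O[Si](C)(C)C(C)(C)C)[C@@H](O[Si](C)(C)C(C)(C)C)C[C@H](O[Si](C)(C)C(C)(C)C)CNC1=O | intermediate
42 | CNP0221503.3 (2′S,2S,4S,9R,13R,14E,16Z,20R,21S,23S) | CCC[C@@H]1OC(=O)[C@@H](C)C[C@@H](C)CCCC[C@@H](O)CCC[C@@H](CC)/C=C/C=C(\COC)CC[C@@H](O)[C@@H](O)C[C@H](O)CNC1=O | target

**Totals**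
Total step count: 22. Longest linear sequence: 15 steps (1–6, 9, 10, 12, 17–22) from anhydride 1.

**Steps most likely to fail and their fallbacks**

Step 21 (the proposed copper-catalysed stereoconvergent macrolactonisation). The fallback sets out from azido acid 36 and returns at 41, using known chemistry only. Staudinger reduction as in step 20 gives amino acid 39, which is N-acylated (THF/aq. NaHCO3, 0 °C) with N-succinimidyl (2S)-2-hydroxypentanoate F1, made from commercial (S)-2-hydroxypentanoic acid, N-hydroxysuccinimide and EDC·HCl. This gives (2S,4S,9R,13R,14E,16Z,20R,21S,23S)-9,20,21,23-tetrakis[(tert-butyldimethylsilyl)oxy]-13-ethyl-24-[(2S)-2-hydroxypentanamido]-17-(methoxymethyl)-2,4-dimethyltetracosa-14,16-dienoic acid F2. Shiina macrolactonisation (MNBA, DMAP, CH2Cl2, 1 mM, rt) then closes the same ester from the acyl side with retention at C2′ and gives 41.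

Step 17 (B-alkyl Suzuki coupling at the hindered 2-bromodiene). The fallback sets out from alkene 32 and alkenylzinc chloride 22 (made from alkyne 18 as in the first half of step 12) and returns at 34. The trisubstituted alkene is built on the eastern half and the halves are joined at C15–C16 instead.
- Hydroboration/oxidation of 32 (9-BBN; NaOH, H2O2) gives (3R,4S,6S)-3,4,6-tris[(tert-butyldimethylsilyl)oxy]-7-chloroheptan-1-ol F3.
- I2, PPh3 and imidazole give (3R,4S,6S)-3,4,6-tris[(tert-butyldimethylsilyl)oxy]-7-chloro-1-iodoheptane F4.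
- Mg in Et2O gives [(3R,4S,6S)-3,4,6-tris[(tert-butyldimethylsilyl)oxy]-7-chloroheptyl]magnesium iodide F5.
- CuI-catalysed anti-carbomagnesiation of the chloromagnesium alkoxide of propargyl alcohol (from i-PrMgCl), then I2, gives (2Z)-2-[(3R,4S,6S)-3,4,6-tris[(tert-butyldimethylsilyl)oxy]-7-chloroheptyl]-3-iodoprop-2-en-1-ol F6.
- NaH and MeI give (1Z,5R,6S,8S)-5,6,8-tris[(tert-butyldimethylsilyl)oxy]-9-chloro-1-iodo-2-(methoxymethyl)non-1-ene F7.
- Negishi coupling of this iodide with 22 (Pd(PPh3)4, THF, rt) delivers 34. Step 11 and the coupling with 20 are then not needed.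

Step 15 (γ-silylallylboration/Tamao oxidation on a β-silyloxy aldehyde). The fallback sets out from aldehyde 26 and returns at diol 31. Iridium-catalysed transfer-hydrogenative anti-(α-acyloxy)allylation ([Ir(cod)Cl]2, (R)-SEGPHOS, 4-cyano-3-nitrobenzoic acid, K3PO4, prop-2-ene-1,1-diyl dibenzoate, 2-propanol, THF, 60 °C) gives (3R,4S,6S)-6-[(tert-butyldimethylsilyl)oxy]-7-chloro-4-hydroxyhept-1-en-3-yl benzoate F8. Methanolysis (K2CO3, MeOH, 0 °C) removes the benzoate and gives 31.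

**Further compounds**
F1 | step 21 | N-succinimidyl (2S)-2-hydroxypentanoate | CCC[C@H](O)C(=O)ON1C(=O)CCC1=O
F2 | step 21 | (2S,4S,9R,13R,14E,16Z,20R,21S,23S)-9,20,21,23-tetrakis[(tert-butyldimethylsilyl)oxy]-13-ethyl-24-[(2S)-2-hydroxypentanamido]-17-(methoxymethyl)-2,4-dimethyltetracosa-14,16-dienoic acid | OC(=O)[C@@H](C)C[C@@H](C)CCCC[C@@H](O[Si](C)(C)C(C)(C)C)CCC[C@@H](CC)/C=C/C=C(\COC)CC[C@@H](O[Si](C)(C)C(C)(C)C)[C@@H](O[Si](C)(C)C(C)(C)C)C[C@H](O[Si](C)(C)C(C)(C)C)CNC(=O)[C@@H](O)CCC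
F3 | step 17 | (3R,4S,6S)-3,4,6-tris[(tert-butyldimethylsilyl)oxy]-7-chloroheptan-1-ol | OCC[C@@H](O[Si](C)(C)C(C)(C)C)[C@@H](O[Si](C)(C)C(C)(C)C)C[C@H](O[Si](C)(C)C(C)(C)C)CCl
F4 | step 17 | (3R,4S,6S)-3,4,6-tris[(tert-butyldimethylsilyl)oxy]-7-chloro-1-iodoheptane | ICC[C@@H](O[Si](C)(C)C(C)(C)C)[C@@H](O[Si](C)(C)C(C)(C)C)C[C@H](O[Si](C)(C)C(C)(C)C)CCl
F5 | step 17 | [(3R,4S,6S)-3,4,6-tris[(tert-butyldimethylsilyl)oxy]-7-chloroheptyl]magnesium iodide | I[Mg]CC[C@@H](O[Si](C)(C)C(C)(C)C)[C@@H](O[Si](C)(C)C(C)(C)C)C[C@H](O[Si](C)(C)C(C)(C)C)CCl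
F6 | step 17 | (2Z)-2-[(3R,4S,6S)-3,4,6-tris[(tert-butyldimethylsilyl)oxy]-7-chloroheptyl]-3-iodoprop-2-en-1-ol | I/C=C(\CO)CC[C@@H](O[Si](C)(C)C(C)(C)C)[C@@H](O[Si](C)(C)C(C)(C)C)C[C@H](O[Si](C)(C)C(C)(C)C)CCl
F7 | step 17 | (1Z,5R,6S,8S)-5,6,8-tris[(tert-butyldimethylsilyl)oxy]-9-chloro-1-iodo-2-(methoxymethyl)non-1-ene | I/C=C(\COC)CC[C@@H](O[Si](C)(C)C(C)(C)C)[C@@H](O[Si](C)(C)C(C)(C)C)C[C@H](O[Si](C)(C)C(C)(C)C)CCl
F8 | step 15 | (3R,4S,6S)-6-[(tert-butyldimethylsilyl)oxy]-7-chloro-4-hydroxyhept-1-en-3-yl benzoate | C=C[C@@H](OC(=O)c1ccccc1)[C@@H](O)C[C@H](O[Si](C)(C)C(C)(C)C)CCl
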